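**Assumptions:** The target is taken exactly as drawn in the SMILES (7''S,8''S, i.e. threo); the sign of rotation is not used. Compounds 2 and 9 are treated as catalogue items; if not, each is one step from (R)-4-benzyl-2-oxazolidinone + chloroacetyl chloride, and from 2',4',6'-trihydroxyacetophenone + BnBr.

## Retrosynthetic overview

1. Target ⇒ global deprotection (1,3-diol acetonide, three phenolic benzyl ethers) of a fully protected flavonolignan.
2. The flavone C-ring is the only ring built in the main sequence, and it is formed last: Claisen–Schmidt condensation of A-ring acetophenone 9 with B-ring aldehyde 8, then I2/DMSO oxidative cyclisation.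
3. The aldehyde is carried as an aryl bromide (Br → Li → CHO), so no aldehyde or Lewis-basic flavone is present during the boron aldol.
4. The C7''–C8'' bond and both stereocentres come from one Evans syn-aldol of an (R)-4-benzyl-N-(aryloxyacetyl)oxazolidinone with 4-(benzyloxy)benzaldehyde (syn aldol = threo; the (R)-auxiliary gives 7''S,8''S).
5. The 8''-O-4' ether is made first, by SN2 of 4-bromo-2,6-dimethoxyphenol on the chloroacetyl imide.

## Route

**Step 1**
Reactants: 1, 4-bromo-2,6-dimethoxyphenol; 2, (R)-4-benzyl-3-(2-chloroacetyl)oxazolidin-2-one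
Product: 3, (R)-4-benzyl-3-[2-(4-bromo-2,6-dimethoxyphenoxy)acetyl]oxazolidin-2-one
Conditions: K2CO3, NaI (cat.), MeCN, rt → 40 °C
Reagents that add atoms: none (both partners are listed reactants)
Why: Williamson-type SN2 of the phenoxide on the activated α-halo imide is much faster than acyl attack by this hindered phenoxide; the auxiliary stereocentre is untouched.

**Step 2**
Reactants: 3; 4, 4-(benzyloxy)benzaldehyde
Product: 5, (R)-4-benzyl-3-[(2R,3S)-3-[4-(benzyloxy)phenyl]-2-(4-bromo-2,6-dimethoxyphenoxy)-3-hydroxypropanoyl]oxazolidin-2-one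
Conditions: Bu2BOTf, i-Pr2NEt, CH2Cl2, −78 → 0 °C; then 4, −78 → 0 °C; pH 7 buffer/MeOH/H2O2, 0 °C
Reagents that add atoms: none
Why: Evans boron aldol: the Z-boron enolate reacts through a Zimmerman–Traxler chair on the face opposite the auxiliary benzyl group, giving the "Evans syn" adduct and setting C8'' (2R here) and C7'' (3S) in one step.

**Step 3**
Reactants: 5
Product: 6, (1S,2S)-1-[4-(benzyloxy)phenyl]-2-(4-bromo-2,6-dimethoxyphenoxy)propane-1,3-diol (plus recovered (R)-4-benzyl-2-oxazolidinone)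
Conditions: NaBH4, THF/H2O (4:1), 0 °C → rt
Reagents that add atoms: none (hydride only)
Why: Reductive cleavage of the N-acyl oxazolidinone to the primary alcohol under near-neutral conditions avoids retro-aldol and C8 epimerisation; the descriptor at C8 changes from R to S only through CIP priority, not geometry.

**Step 4**
Reactants: 6
Product: 7, (4S,5S)-4-[4-(benzyloxy)phenyl]-5-(4-bromo-2,6-dimethoxyphenoxy)-2,2-dimethyl-1,3-dioxane
Conditions: 2,2-dimethoxypropane, PPTS (cat.), acetone, rt
Reagents that add atoms: 2,2-dimethoxypropane, COC(C)(C)OC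
Why: Acetonide formation (transacetalisation) of the 1,3-diol protects both hydroxyls for the organolithium, base and oxidation steps; these mild conditions do not ionise the benzylic C–O bond.

**Step 5**
Reactants: 7
Product: 8, 4-{[(4S,5S)-4-[4-(benzyloxy)phenyl]-2,2-dimethyl-1,3-dioxan-5-yl]oxy}-3,5-dimethoxybenzaldehyde
Conditions: n-BuLi, THF, −78 °C; then DMF, −78 → 0 °C; aq. NH4Cl
Reagents that add atoms: N,N-dimethylformamide, CN(C)C=O (supplies the CHO)
Why: Br/Li exchange followed by Bouveault formylation; the acetal and benzyl ether are inert at −78 °C and neither stereocentre is acidic.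

**Step 6**
Reactants: 8; 9, 1-[2,4-bis(benzyloxy)-6-hydroxyphenyl]ethan-1-one
Product: 10, (E)-1-[2,4-bis(benzyloxy)-6-hydroxyphenyl]-3-[4-{[(4S,5S)-4-[4-(benzyloxy)phenyl]-2,2-dimethyl-1,3-dioxan-5-yl]oxy}-3,5-dimethoxyphenyl]prop-2-en-1-one
Conditions: KOH (50% aq.), EtOH/THF, rt, 24–48 h
Reagents that add atoms: none
Why: Claisen–Schmidt condensation gives the E-2'-hydroxychalcone; the acetonide, benzyl ethers and the alkyl aryl ether are base-stable, and no free alkoxide is present to displace the aryloxide.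

**Step 7**
Reactants: 10
Product: 11, 5,7-bis(benzyloxy)-2-[4-{[(4S,5S)-4-[4-(benzyloxy)phenyl]-2,2-dimethyl-1,3-dioxan-5-yl]oxy}-3,5-dimethoxyphenyl]-4H-chromen-4-one
Conditions: I2 (10 mol%), DMSO, 110 °C, 2–3 h
Reagents that add atoms: none (net loss of 2 H)
Why: Iodine/DMSO oxidative cyclisation of the 2'-hydroxychalcone (oxa-Michael addition, then iodination/HI elimination with DMSO regenerating I2) closes the pyranone ring without touching the side-chain stereocentres.

**Step 8**
Reactants: 11
Product: 12, 5,7-bis(benzyloxy)-2-[4-{[(1S,2S)-1-[4-(benzyloxy)phenyl]-1,3-dihydroxypropan-2-yl]oxy}-3,5-dimethoxyphenyl]-4H-chromen-4-one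
Conditions: AcOH/THF/H2O (3:1:1), 45 °C
Reagents that add atoms: none (water supplies only H to the product)
Why: Mild acetal hydrolysis, done while the para-oxygen is still benzylated, so C7'' is not prone to quinone-methide epimerisation; no alcohol solvent is present to etherify C7''.

**Step 9**
Reactants: 12
Product: 13, target, (7''S,8''S)-4'',5,7-trihydroxy-3',5'-dimethoxy-4',8''-oxyflavonolignan-7'',9''-diol
Conditions: H2 (1 atm), 10% Pd/C, THF/MeOH, rt, stopped at full conversion
Reagents that add atoms: none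
Why: Hydrogenolysis of the three aryl benzyl ethers under neutral conditions; the flavone C2=C3 bond and the secondary benzylic alcohol are normally retained at 1 atm without acid.

## Compound list

1 | 4-bromo-2,6-dimethoxyphenol | COc1cc(Br)cc(OC)c1O | starting material
2 | (R)-4-benzyl-3-(2-chloroacetyl)oxazolidin-2-one | O=C(CCl)N1C(=O)OC[C@H]1Cc1ccccc1 | starting material
3 | (R)-4-benzyl-3-[2-(4-bromo-2,6-dimethoxyphenoxy)acetyl]oxazolidin-2-one | COc1cc(Br)cc(OC)c1OCC(=O)N1C(=O)OC[C@H]1Cc1ccccc1 | intermediate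
4 | 4-(benzyloxy)benzaldehyde | O=Cc1ccc(OCc2ccccc2)cc1 | starting material
5 | (R)-4-benzyl-3-[(2R,3S)-3-[4-(benzyloxy)phenyl]-2-(4-bromo-2,6-dimethoxyphenoxy)-3-hydroxypropanoyl]oxazolidin-2-one | COc1cc(Br)cc(OC)c1O[C@@H](C(=O)N1C(=O)OC[C@H]1Cc1ccccc1)[C@@H](O)c1ccc(OCc2ccccc2)cc1 | intermediate
6 | (1S,2S)-1-[4-(benzyloxy)phenyl]-2-(4-bromo-2,6-dimethoxyphenoxy)propane-1,3-diol | COc1cc(Br)cc(OC)c1O[C@@H](CO)[C@@H](O)c1ccc(OCc2ccccc2)cc1 | intermediate
7 | (4S,5S)-4-[4-(benzyloxy)phenyl]-5-(4-bromo-2,6-dimethoxyphenoxy)-2,2-dimethyl-1,3-dioxane | COc1cc(Br)cc(OC)c1O[C@H]1COC(C)(C)O[C@H]1c1ccc(OCc2ccccc2)cc1 | intermediate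
8 | 4-{[(4S,5S)-4-[4-(benzyloxy)phenyl]-2,2-dimethyl-1,3-dioxan-5-yl]oxy}-3,5-dimethoxybenzaldehyde | COc1cc(C=O)cc(OC)c1O[C@H]1COC(C)(C)O[C@H]1c1ccc(OCc2ccccc2)cc1 | intermediate
9 | 1-[2,4-bis(benzyloxy)-6-hydroxyphenyl]ethan-1-one | CC(=O)c1c(O)cc(OCc2ccccc2)cc1OCc1ccccc1 | starting material
10 | (E)-2'-hydroxy-4',6'-bis(benzyloxy)chalcone carrying the (4S,5S)-dioxanyl ether of 8 on the B-ring | COc1cc(/C=C/C(=O)c2c(O)cc(OCc3ccccc3)cc2OCc2ccccc2)cc(OC)c1O[C@H]1COC(C)(C)O[C@H]1c1ccc(OCc2ccccc2)cc1 | intermediate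
11 | 5,7-bis(benzyloxy)-2-[4-{[(4S,5S)-4-[4-(benzyloxy)phenyl]-2,2-dimethyl-1,3-dioxan-5-yl]oxy}-3,5-dimethoxyphenyl]-4H-chromen-4-one | COc1cc(-c2cc(=O)c3c(OCc4ccccc4)cc(OCc4ccccc4)cc3o2)cc(OC)c1O[C@H]1COC(C)(C)O[C@H]1c1ccc(OCc2ccccc2)cc1 | intermediate
12 | 5,7-bis(benzyloxy)-2-[4-{[(1S,2S)-1-[4-(benzyloxy)phenyl]-1,3-dihydroxypropan-2-yl]oxy}-3,5-dimethoxyphenyl]-4H-chromen-4-one | COc1cc(-c2cc(=O)c3c(OCc4ccccc4)cc(OCc4ccccc4)cc3o2)cc(OC)c1O[C@@H](CO)[C@@H](O)c1ccc(OCc2ccccc2)cc1 | intermediate
13 | (7''S,8''S)-4'',5,7-trihydroxy-3',5'-dimethoxy-4',8''-oxyflavonolignan-7'',9''-diol | COc1cc(-c2cc(=O)c3c(O)cc(O)cc3o2)cc(OC)c1O[C@@H](CO)[C@@H](O)c1ccc(O)cc1 | target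

## Summary

Total steps: 9. Longest linear sequence: 9 (1 → 3 → 5 → 6 → 7 → 8 → 10 → 11 → 12 → 13); compounds 2, 4 and 9 enter as purchased materials.

Steps most likely to fail, each with a fallback that changes the approach:

1. **Step 7 (I2/DMSO at 110 °C next to an acetonide and an electron-rich benzylic C–O bond).** Traces of HI may cleave the acetal or ionise C7''. Fallback: build the flavone by a Baker–Venkataraman route instead. Oxidise 8 to the acid (Pinnick), esterify the 2-OH of 9, migrate the acyl group with LiHMDS, and cyclodehydrate the 1,3-diketone with catalytic TsOH at rt.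
2. **Step 2 (boron aldol of a hindered 2,6-dimethoxyaryloxyacetyl imide).** Enolisation or diastereoselectivity may be poor. Fallback: a chiral-pool route. Mitsunobu etherification of methyl (R)-2-hydroxy-3-(TBDPS-oxy)propanoate with phenol 1 sets 8''S by inversion; DIBAL then gives the aldehyde, and chelation-controlled addition of 4-BnOC6H4MgBr sets the 7'',8''-syn (threo) carbinol.
3. **Step 1 (phenoxide alkylation in the presence of the imide).** Acyl transfer or auxiliary cleavage could compete. Fallback: acylate the auxiliary instead of alkylating the phenol. Treat 1 with tert-butyl bromoacetate, remove the ester with TFA, and couple the aryloxyacetic acid to (R)-4-benzyl-2-oxazolidinone via the pivaloyl mixed anhydride (PivCl, Et3N, LiCl).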